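**Retrosynthetic overview**
- The target is a linear hexa-ether of seven benzene rings, A–O–B–O–C–O–D–O–E–O–F–O–G (rings lettered left to right along the SMILES). It is carried as its heptadeca-O-methyl ether and demethylated last.
- Key disconnection: the C–O–D ether, between an A–B–C trimer phenol and a D–E–F–G tetramer. The ring-D carbon, normally a nucleophilic arene carbon, is reversed into an aryl-cation equivalent, an aryl(2,4,6-trimethoxyphenyl)-λ3-iodane made from the aryl iodide, and is attacked by the phenoxide oxygen.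
- The other five ethers are cut the same way (hindered 2,6-dioxygenated phenoxide plus aryl-λ3-iodane at the unhindered carbon): B–C, then A–BC; D–E; F–G, then FG–DE.
- Rings C and E enter as ortho-mesyloxy aryl iodides. Their iodine(III) is therefore generated before an ortho-aryloxy group exists (which would cyclise onto it), and KOH later unmasks the phenol that forms the next ether.
- No ring is constructed; all seven come from commercial phenols and iodoarenes. Order of union: [C+B]→A, [E+D], [G+F]→[DE], then ABC + DEFG.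

Assumption: the target has no stereocentre, so there is no enantiomer to select; its only C–C bonds lie inside the benzene rings, so the strategic bonds are the six aryl C–O bonds.

**Route**

Step 1
Reactants: 1 2,6-dimethoxyphenol (syringol)
Product: 2 4-iodo-2,6-dimethoxyphenol
Conditions: NIS (1.0 equiv), TsOH·H2O (5 mol %), MeCN, 0 °C to rt, dark
Reagents that add atoms: N-iodosuccinimide, O=C1CCC(=O)N1I
Why: Electrophilic aromatic iodination (SEAr); the position para to the free OH is the only strongly activated one because both ortho positions carry OMe.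

Step 2
Reactants: 3 2,3,4-trimethoxyphenol
Product: 4 6-iodo-2,3,4-trimethoxyphenol
Conditions: NIS (1.0 equiv), MeCN, 0 °C to rt
Reagents that add atoms: N-iodosuccinimide, O=C1CCC(=O)N1I
Why: SEAr iodination; para to OH is blocked, and C6 (ortho to OH, para to the 3-OMe) is more activated than C5.

Step 3
Reactants: 4 6-iodo-2,3,4-trimethoxyphenol
Product: 5 6-iodo-2,3,4-trimethoxyphenyl methanesulfonate
Conditions: MsCl (1.2 equiv), Et3N, CH2Cl2, 0 °C
Reagents that add atoms: methanesulfonyl chloride, CS(=O)(=O)Cl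
Why: O-sulfonylation of the phenol; the mesylate masks the oxygen ortho to iodine (a free ortho-OH is incompatible with iodine(III)) and makes this ring the electron-poorer ligand in the later aryl transfer.

Step 4
Reactants: 6 1-iodo-3,5-dimethoxybenzene
Product: 8 2-iodo-4,6-dimethoxybenzaldehyde, via iminium salt 7 (not isolated)
Conditions: POCl3 (1.5 equiv), DMF, 0 to 90 °C; then aq. NaOH to pH 6–7
Reagents that add atoms: N,N-dimethylformamide, CN(C)C=O; water, O
Why: Vilsmeier–Haack formylation; attack occurs at C2 (para to one OMe, ortho to the other, next to iodine) rather than at the more hindered C4 between the two OMe groups, as known for 1-bromo-3,5-dimethoxybenzene.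

Step 5
Reactants: 8 2-iodo-4,6-dimethoxybenzaldehyde
Product: 10 2-iodo-4,6-dimethoxyphenol, via aryl formate 9 (not isolated)
Conditions: mCPBA (1.2 equiv), CH2Cl2, 0 °C to rt; then K2CO3 (cat.), MeOH, rt
Reagents that add atoms: 3-chloroperbenzoic acid, OOC(=O)c1cccc(Cl)c1
Why: Dakin-type Baeyer–Villiger oxidation; the electron-rich aryl group migrates to give the formate, which is methanolysed to the phenol, and the aryl iodide is not oxidised by mCPBA without strong acid.

Step 6
Reactants: 10 2-iodo-4,6-dimethoxyphenol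
Product: 11 2-iodo-4,6-dimethoxyphenyl methanesulfonate
Conditions: MsCl (1.2 equiv), Et3N, CH2Cl2, 0 °C
Reagents that add atoms: methanesulfonyl chloride, CS(=O)(=O)Cl
Why: O-sulfonylation, for the same reasons as in step 3.

Step 7
Reactants: 5 6-iodo-2,3,4-trimethoxyphenyl methanesulfonate (1.2 equiv); 2 4-iodo-2,6-dimethoxyphenol
Product: 14 6-(4-iodo-2,6-dimethoxyphenoxy)-2,3,4-trimethoxyphenyl methanesulfonate (B–C dimer), via diacetoxyiodane 12 (not isolated), via TMP-iodonium tosylate 13 (not isolated)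
Conditions: mCPBA (1.0 equiv), AcOH/CH2Cl2, rt to 40 °C; then 1,3,5-trimethoxybenzene (1.5 equiv), TsOH·H2O (1.0 equiv), 0 °C to rt; evaporate; then 2, K2CO3 (4 equiv), MeCN, 55 °C
Reagents that add atoms: none
Why: Oxidation of ArI to ArI(OAc)2 and acid-promoted SEAr on 1,3,5-trimethoxybenzene give the aryl(TMP)iodonium salt, an aryl-cation equivalent, and metal-free O-arylation of the phenoxide (ligand exchange and reductive ligand coupling at iodine(III)) transfers the less electron-rich, ortho-substituted aryl while TMP leaves as TMP–I; the aryl iodide of 2 is inert.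

Step 8
Reactants: 14 B–C dimer iodide (1.2 equiv); 15 2,4,6-trimethoxyphenol
Product: 18 6-[2,6-dimethoxy-4-(2,4,6-trimethoxyphenoxy)phenoxy]-2,3,4-trimethoxyphenyl methanesulfonate (A–B–C trimer mesylate), via diacetoxyiodane 16 (not isolated), via TMP-iodonium tosylate 17 (not isolated)
Conditions: mCPBA (1.0 equiv), AcOH/CH2Cl2, rt; then 1,3,5-trimethoxybenzene (1.5 equiv), TsOH·H2O (1.0 equiv), 0 °C to rt; evaporate; then 15, K2CO3 (4 equiv), MeCN, 55 °C
Reagents that add atoms: none
Why: Same one-pot aryl(TMP)iodonium formation and diaryliodonium O-arylation; no strong acid is present until the TMB trap is there, so the I(III) centre is captured by TMB and not by the substrate's own rings, and the iodine sits para to the ether so it cannot cyclise.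

Step 9
Reactants: 18 A–B–C trimer mesylate
Product: 19 6-[2,6-dimethoxy-4-(2,4,6-trimethoxyphenoxy)phenoxy]-2,3,4-trimethoxyphenol (A–B–C trimer phenol)
Conditions: KOH (5 equiv), MeOH/THF/H2O, 60 °C; then aq. HCl
Reagents that add atoms: none
Why: Sulfonate ester hydrolysis by hydroxide attack at sulfur (S–O cleavage); methyl and diaryl ethers are inert to base.

Step 10
Reactants: 11 2-iodo-4,6-dimethoxyphenyl methanesulfonate (1.2 equiv); 2 4-iodo-2,6-dimethoxyphenol
Product: 22 2-(4-iodo-2,6-dimethoxyphenoxy)-4,6-dimethoxyphenyl methanesulfonate (D–E dimer mesylate), via diacetoxyiodane 20 (not isolated), via TMP-iodonium tosylate 21 (not isolated)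
Conditions: mCPBA (1.0 equiv), AcOH/CH2Cl2, rt to 40 °C; then 1,3,5-trimethoxybenzene (1.5 equiv), TsOH·H2O (1.0 equiv), 0 °C to rt; evaporate; then 2, K2CO3 (4 equiv), MeCN, 55 °C
Reagents that add atoms: none
Why: One-pot aryl(TMP)iodonium formation and diaryliodonium O-arylation as in step 7; the ortho-mesyloxy aryl is the electron-poorer ligand and is transferred.

Step 11
Reactants: 22 D–E dimer mesylate
Product: 23 2-(4-iodo-2,6-dimethoxyphenoxy)-4,6-dimethoxyphenol (D–E dimer phenol)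
Conditions: KOH (5 equiv), MeOH/THF/H2O, 60 °C; then aq. HCl
Reagents that add atoms: none
Why: Sulfonate ester hydrolysis at sulfur; the aryl iodide and the ethers are untouched by hydroxide.

Step 12
Reactants: 24 5-iodo-1,2,3-trimethoxybenzene (1.2 equiv); 2 4-iodo-2,6-dimethoxyphenol
Product: 27 5-(4-iodo-2,6-dimethoxyphenoxy)-1,2,3-trimethoxybenzene (F–G dimer), via diacetoxyiodane 25 (not isolated), via TMP-iodonium tosylate 26 (not isolated)
Conditions: mCPBA (1.0 equiv), AcOH/CH2Cl2, rt; then 1,3,5-trimethoxybenzene (1.5 equiv), TsOH·H2O (1.0 equiv), 0 °C to rt; evaporate; then 2, K2CO3 (4 equiv), MeCN, 55 °C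
Reagents that add atoms: none
Why: One-pot aryl(TMP)iodonium formation and diaryliodonium O-arylation; the 3,4,5-trimethoxyphenyl ipso carbon (two meta-OMe) is less electron-rich than that of TMP and is the one transferred.

Step 13
Reactants: 27 F–G dimer iodide (1.2 equiv); 23 D–E dimer phenol
Product: 30 5-{4-[2-(4-iodo-2,6-dimethoxyphenoxy)-4,6-dimethoxyphenoxy]-2,6-dimethoxyphenoxy}-1,2,3-trimethoxybenzene (D–E–F–G tetramer iodide), via diacetoxyiodane 28 (not isolated), via TMP-iodonium tosylate 29 (not isolated)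
Conditions: mCPBA (1.0 equiv), AcOH/CH2Cl2, rt; then 1,3,5-trimethoxybenzene (2 equiv), TsOH·H2O (1.0 equiv), 0 °C to rt; evaporate; then 23, K2CO3 (4 equiv), MeCN, 55 °C
Reagents that add atoms: none
Why: Same iodonium formation and O-arylation; the iodide of 23 is added only after the oxidant is consumed and is inert to the metal-free arylation, so it survives as the handle for step 14.

Step 14
Reactants: 30 D–E–F–G tetramer iodide (1.2 equiv); 19 A–B–C trimer phenol
Product: 33 heptadeca-O-methyl ether of the target, via diacetoxyiodane 31 (not isolated), via TMP-iodonium tosylate 32 (not isolated)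
Conditions: mCPBA (1.0 equiv), AcOH/CH2Cl2, rt; then 1,3,5-trimethoxybenzene (3 equiv), TsOH·H2O (1.0 equiv), 0 °C to rt; evaporate; then 19, K2CO3 (4 equiv), MeCN, 60 °C
Reagents that add atoms: none
Why: Convergent key union by polarity reversal: the ring-D carbon para to oxygen, intrinsically nucleophilic, becomes an electrophile as the aryl(TMP)-λ3-iodane and is joined to the hindered phenoxide of 19 by ligand coupling at iodine(III) (diaryliodonium O-arylation, which tolerates di-ortho-substituted phenols); no stereocentre is formed.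

Step 15
Reactants: 33 heptadeca-O-methyl ether of the target
Product: 34 target heptamer (17 free OH)
Conditions: BBr3 (40 equiv), CH2Cl2, −78 °C to rt, Ar; then MeOH/H2O, 0 °C; Sephadex LH-20 under Ar
Reagents that add atoms: none
Why: Lewis-acid O-demethylation of all 17 aryl methyl ethers (bromide attacks the methyl carbon, SN2); the diaryl ether bonds survive because neither of their carbons can be attacked by bromide.

**Compound list**
1 | 2,6-dimethoxyphenol (syringol) | COc1cccc(OC)c1O | starting material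
2 | 4-iodo-2,6-dimethoxyphenol | COc1cc(I)cc(OC)c1O | intermediate
3 | 2,3,4-trimethoxyphenol | COc1ccc(O)c(OC)c1OC | starting material
4 | 6-iodo-2,3,4-trimethoxyphenol | COc1cc(I)c(O)c(OC)c1OC | intermediate
5 | 6-iodo-2,3,4-trimethoxyphenyl methanesulfonate | COc1cc(I)c(OS(C)(=O)=O)c(OC)c1OC | intermediate
6 | 1-iodo-3,5-dimethoxybenzene | COc1cc(I)cc(OC)c1 | starting material
7 | (2-iodo-4,6-dimethoxybenzylidene)dimethyliminium dichlorophosphate | C[N+](C)=Cc1c(I)cc(OC)cc1OC.[O-]P(=O)(Cl)Cl | intermediate (not isolated)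
8 | 2-iodo-4,6-dimethoxybenzaldehyde | COc1cc(I)c(C=O)c(OC)c1 | intermediate
9 | 2-iodo-4,6-dimethoxyphenyl formate | COc1cc(I)c(OC=O)c(OC)c1 | intermediate (not isolated)
10 | 2-iodo-4,6-dimethoxyphenol | COc1cc(I)c(O)c(OC)c1 | intermediate
11 | 2-iodo-4,6-dimethoxyphenyl methanesulfonate | COc1cc(I)c(OS(C)(=O)=O)c(OC)c1 | intermediate
12 | 6-(diacetoxy-λ3-iodanyl)-2,3,4-trimethoxyphenyl methanesulfonate | COc1cc(I(OC(C)=O)OC(C)=O)c(OS(C)(=O)=O)c(OC)c1OC | intermediate (not isolated)
13 | [2-(methanesulfonyloxy)-3,4,5-trimethoxyphenyl](2,4,6-trimethoxyphenyl)iodonium tosylate | COc1cc([I+]c2c(OC)cc(OC)cc2OC)c(OS(C)(=O)=O)c(OC)c1OC.Cc1ccc(S(=O)(=O)[O-])cc1 | intermediate (not isolated)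
14 | 6-(4-iodo-2,6-dimethoxyphenoxy)-2,3,4-trimethoxyphenyl methanesulfonate (B–C dimer) | COc1cc(Oc2c(OC)cc(I)cc2OC)c(OS(C)(=O)=O)c(OC)c1OC | intermediate
15 | 2,4,6-trimethoxyphenol | COc1cc(OC)c(O)c(OC)c1 | starting material
16 | 6-[4-(diacetoxy-λ3-iodanyl)-2,6-dimethoxyphenoxy]-2,3,4-trimethoxyphenyl methanesulfonate | COc1cc(Oc2c(OC)cc(I(OC(C)=O)OC(C)=O)cc2OC)c(OS(C)(=O)=O)c(OC)c1OC | intermediate (not isolated)
17 | {3,5-dimethoxy-4-[2-(methanesulfonyloxy)-3,4,5-trimethoxyphenoxy]phenyl}(2,4,6-trimethoxyphenyl)iodonium tosylate | COc1cc(Oc2c(OC)cc([I+]c3c(OC)cc(OC)cc3OC)cc2OC)c(OS(C)(=O)=O)c(OC)c1OC.Cc1ccc(S(=O)(=O)[O-])cc1 | intermediate (not isolated)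
18 | 6-[2,6-dimethoxy-4-(2,4,6-trimethoxyphenoxy)phenoxy]-2,3,4-trimethoxyphenyl methanesulfonate (A–B–C trimer mesylate) | COc1cc(Oc2c(OC)cc(Oc3c(OC)cc(OC)cc3OC)cc2OC)c(OS(C)(=O)=O)c(OC)c1OC | intermediate
19 | 6-[2,6-dimethoxy-4-(2,4,6-trimethoxyphenoxy)phenoxy]-2,3,4-trimethoxyphenol (A–B–C trimer phenol) | COc1cc(Oc2c(OC)cc(Oc3c(OC)cc(OC)cc3OC)cc2OC)c(O)c(OC)c1OC | intermediate
20 | 2-(diacetoxy-λ3-iodanyl)-4,6-dimethoxyphenyl methanesulfonate | COc1cc(I(OC(C)=O)OC(C)=O)c(OS(C)(=O)=O)c(OC)c1 | intermediate (not isolated)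
21 | [2-(methanesulfonyloxy)-3,5-dimethoxyphenyl](2,4,6-trimethoxyphenyl)iodonium tosylate | COc1cc([I+]c2c(OC)cc(OC)cc2OC)c(OS(C)(=O)=O)c(OC)c1.Cc1ccc(S(=O)(=O)[O-])cc1 | intermediate (not isolated)
22 | 2-(4-iodo-2,6-dimethoxyphenoxy)-4,6-dimethoxyphenyl methanesulfonate (D–E dimer mesylate) | COc1cc(Oc2c(OC)cc(I)cc2OC)c(OS(C)(=O)=O)c(OC)c1 | intermediate
23 | 2-(4-iodo-2,6-dimethoxyphenoxy)-4,6-dimethoxyphenol (D–E dimer phenol) | COc1cc(Oc2c(OC)cc(I)cc2OC)c(O)c(OC)c1 | intermediate
24 | 5-iodo-1,2,3-trimethoxybenzene | COc1cc(I)cc(OC)c1OC | starting material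
25 | 5-(diacetoxy-λ3-iodanyl)-1,2,3-trimethoxybenzene | COc1cc(I(OC(C)=O)OC(C)=O)cc(OC)c1OC | intermediate (not isolated)
26 | (3,4,5-trimethoxyphenyl)(2,4,6-trimethoxyphenyl)iodonium tosylate | COc1cc([I+]c2c(OC)cc(OC)cc2OC)cc(OC)c1OC.Cc1ccc(S(=O)(=O)[O-])cc1 | intermediate (not isolated)
27 | 5-(4-iodo-2,6-dimethoxyphenoxy)-1,2,3-trimethoxybenzene (F–G dimer) | COc1cc(Oc2c(OC)cc(I)cc2OC)cc(OC)c1OC | intermediate
28 | 5-[4-(diacetoxy-λ3-iodanyl)-2,6-dimethoxyphenoxy]-1,2,3-trimethoxybenzene | COc1cc(Oc2c(OC)cc(I(OC(C)=O)OC(C)=O)cc2OC)cc(OC)c1OC | intermediate (not isolated)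
29 | [3,5-dimethoxy-4-(3,4,5-trimethoxyphenoxy)phenyl](2,4,6-trimethoxyphenyl)iodonium tosylate | COc1cc(Oc2c(OC)cc([I+]c3c(OC)cc(OC)cc3OC)cc2OC)cc(OC)c1OC.Cc1ccc(S(=O)(=O)[O-])cc1 | intermediate (not isolated)
30 | 5-{4-[2-(4-iodo-2,6-dimethoxyphenoxy)-4,6-dimethoxyphenoxy]-2,6-dimethoxyphenoxy}-1,2,3-trimethoxybenzene (D–E–F–G tetramer iodide) | COc1cc(Oc2c(OC)cc(Oc3c(Oc4c(OC)cc(I)cc4OC)cc(OC)cc3OC)cc2OC)cc(OC)c1OC | intermediate
31 | diacetoxy-λ3-iodane of 30 (I(OAc)2 in place of I on ring D) | COc1cc(Oc2c(OC)cc(Oc3c(Oc4c(OC)cc(I(OC(C)=O)OC(C)=O)cc4OC)cc(OC)cc3OC)cc2OC)cc(OC)c1OC | intermediate (not isolated)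
32 | aryl(2,4,6-trimethoxyphenyl)iodonium tosylate of 30 (iodonium on ring D) | COc1cc(Oc2c(OC)cc(Oc3c(Oc4c(OC)cc([I+]c5c(OC)cc(OC)cc5OC)cc4OC)cc(OC)cc3OC)cc2OC)cc(OC)c1OC.Cc1ccc(S(=O)(=O)[O-])cc1 | intermediate (not isolated)
33 | heptadeca-O-methyl ether of the target (A–O–B–O–C–O–D–O–E–O–F–O–G, all 17 OH as OMe) | COc1cc(Oc2c(OC)cc(Oc3c(Oc4c(OC)cc(Oc5c(Oc6c(OC)cc(Oc7c(OC)cc(OC)cc7OC)cc6OC)cc(OC)c(OC)c5OC)cc4OC)cc(OC)cc3OC)cc2OC)cc(OC)c1OC | intermediate
34 | CNP0351377.0, heptamer with 17 free OH (achiral) | Oc1cc(O)c(Oc2cc(O)c(Oc3cc(O)c(O)c(O)c3Oc3cc(O)c(Oc4cc(O)cc(O)c4Oc4cc(O)c(Oc5cc(O)c(O)c(O)c5)c(O)c4)c(O)c3)c(O)c2)c(O)c1 | target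

**Totals**
Total step count: 15. Longest linear sequence: 8 steps (6 → 8 → 10 → 11 → 22 → 23 → 30 → 33 → 34).

**Steps most likely to fail, with fallbacks**

Step 14 is the most exposed. Tetramer 30 carries four electron-rich rings that can compete with 1,3,5-trimethoxybenzene for the iodine(III) centre, and the union with the di-ortho-substituted phenol 19 is the most hindered. The fallback moves the last bond to the E–O–F ether (5 + 2 instead of 3 + 4), so that iodine(III) is only ever generated on two-ring iodides. It sets out from 22, which is oxidised as in step 10 to the diacetoxyiodane of 22 F1 and converted with 1,3,5-trimethoxybenzene/TsOH into the aryl(TMP)iodonium tosylate of 22 F2. Coupling of F2 with trimer phenol 19 (K2CO3, MeCN, 55 °C) gives the A–B–C–D–E pentamer mesylate F3, and KOH/MeOH cleaves it to the A–B–C–D–E pentamer phenol F4. Arylation of F4 with iodonium salt 29, generated from 27 as in step 13, comes back to the route at 33.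

Step 10 (the same concern holds for its twin, step 7) is the second risk. The ortho-mesyloxy iodonium salt 21 may lose its sulfonyl group to the phenoxide of 2, or couple slowly at the tri-ortho-substituted centre. The fallback makes this one ether by copper catalysis instead of through iodine(III). It sets out from aldehyde 8: CuI/picolinic acid/K3PO4 in DMSO at 80 °C couples the formyl-activated C–I bond of 8 with phenol 2 to give 2-(4-iodo-2,6-dimethoxyphenoxy)-4,6-dimethoxybenzaldehyde F5. Dakin oxidation (mCPBA, then K2CO3/MeOH) passes through 2-(4-iodo-2,6-dimethoxyphenoxy)-4,6-dimethoxyphenyl formate F6 and comes back to the route at phenol 23, bypassing steps 5, 6, 10 and 11.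

Step 15 is the third risk. Seventeen demethylations must all go to completion, and the free polyphenol with its pyrogallol units is air-sensitive and hard to purify. The fallback sets out from 33 and switches to nucleophilic demethylation (sodium dodecanethiolate, NMP, 130 °C, Ar). After acidic work-up the crude polyphenol is acetylated (Ac2O, pyridine) to the heptadecaacetate of 34 F7, which is stable and can be purified on silica. Degassed HCl/MeOH then releases the phenol and comes back to the route at 34.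

**Further compounds**
F1 | step 14 | 2-[4-(diacetoxy-λ3-iodanyl)-2,6-dimethoxyphenoxy]-4,6-dimethoxyphenyl methanesulfonate | COc1cc(Oc2c(OC)cc(I(OC(C)=O)OC(C)=O)cc2OC)c(OS(C)(=O)=O)c(OC)c1
F2 | step 14 | {3,5-dimethoxy-4-[2-(methanesulfonyloxy)-3,5-dimethoxyphenoxy]phenyl}(2,4,6-trimethoxyphenyl)iodonium tosylate | COc1cc(Oc2c(OC)cc([I+]c3c(OC)cc(OC)cc3OC)cc2OC)c(OS(C)(=O)=O)c(OC)c1.Cc1ccc(S(=O)(=O)[O-])cc1
F3 | step 14 | A–B–C–D–E pentamer mesylate (permethylated, OMs on the ring-E oxygen that will bind ring F) | COc1cc(Oc2c(OC)cc(Oc3c(Oc4c(OC)cc(Oc5c(OC)cc(OC)cc5OC)cc4OC)cc(OC)c(OC)c3OC)cc2OC)c(OS(C)(=O)=O)c(OC)c1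
F4 | step 14 | A–B–C–D–E pentamer phenol (permethylated, free OH on ring E) | COc1cc(Oc2c(OC)cc(Oc3c(Oc4c(OC)cc(Oc5c(OC)cc(OC)cc5OC)cc4OC)cc(OC)c(OC)c3OC)cc2OC)c(O)c(OC)c1
F5 | step 10 | 2-(4-iodo-2,6-dimethoxyphenoxy)-4,6-dimethoxybenzaldehyde | COc1cc(Oc2c(OC)cc(I)cc2OC)c(C=O)c(OC)c1
F6 | step 10 | 2-(4-iodo-2,6-dimethoxyphenoxy)-4,6-dimethoxyphenyl formate | COc1cc(Oc2c(OC)cc(I)cc2OC)c(OC=O)c(OC)c1
F7 | step 15 | heptadeca-O-acetate of 34 | CC(=O)Oc1cc(Oc2c(OC(C)=O)cc(Oc3c(Oc4c(OC(C)=O)cc(Oc5c(Oc6c(OC(C)=O)cc(Oc7c(OC(C)=O)cc(OC(C)=O)cc7OC(C)=O)cc6OC(C)=O)cc(OC(C)=O)c(OC(C)=O)c5OC(C)=O)cc4OC(C)=O)cc(OC(C)=O)cc3OC(C)=O)cc2OC(C)=O)cc(OC(C)=O)c1OC(C)=O
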